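## Analysis of the target

CNP0224658.3 (compound 60) is a 19-membered carbocycle that passes through three smaller rings: a 4,5-dimethylcyclohexene, a 3-acyltetronic acid spiro-fused to it through tetronate C5, and a 2,3,4-trisubstituted thiolane that belongs to the macrocycle through C3 and C4. It has eight stereocentres. Three sit on the cyclohexene (the carbon carrying the diene chain, the adjacent spiro carbon whose oxygen is cis to that chain, and the C-methyl carbon, which is cis to the chain across the ring). One is an isolated carbinol between the E,E-diene and the E-alkene, with no neighbour to relay stereochemistry. The last four are the exocyclic C-methyl carbon and the all-trans thiolane C2, C3 and C4. Thiolane C2 is α to the keto acid and C4 is α to the acyl ketone, so both are enolisable, and their trans arrangement to the C3 substituent is the thermodynamic one. The 3-acyltetronic acid and the α-keto acid are acidic and electrophilic, the sulfide is oxidisable, and the ring alkene is β,γ to the spiro carbon, so these groups have to appear late or stay masked. The hard points are the fully substituted spiro carbon next to a stereocentre, the closure of a 19-membered ring with three alkenes of fixed geometry, and the timing of the carbonyl groups. The strategy rests on one feature: the spiro carbon (tetronate C5) is a tertiary carbinol carbon bonded to the enol carbon C4, so the array O–C5–C4–C3–C2(=O) is a ketone carbonyl carbon plus a three-carbon propiolate unit.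

## Retrosynthetic reasoning

**Oxidation level and protection.** Target 60 is traced to macrocycle 55 by redox and deprotection only. The acyl ketone and the α-keto group are carried as secondary carbinols (diol 56) so that a single oxidation gives diketone 57. The tetronic acid stays as its methyl ether and the acid as its methyl ester until 58 and 59. This keeps the most acidic and electrophilic sites masked until the ring exists.

**Macrocycle.** In 55 the single bond in the middle of the E,E-diene is cut, which gives seco compound 54 with an alkenylstannane on the cyclohexene side chain and an alkenyl iodide at the end of the thiolane side chain. Both sp2 termini can be made with defined geometry beforehand, the Stille coupling transfers that geometry, no stereocentre is involved, and the closure is far from the congested spiro carbon.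

**Tetronate–thiolane bond.** 54 is cut between tetronate C3 and the carbinol carbon, giving 3-lithiotetronate 53 (from stannane 23) and thiolane aldehyde 52. The spiro carbon has no hydrogen, so C3 is the only acidic site of the methyl tetronate, and an aldehyde is the cleanest electrophile for it.

**Spirotetronate (key disconnection).** Stannane 23 comes from spirobutenolide 19 by side-chain work (20, 21, 22). In 19 the bonds from the spiro carbon to the enol carbon and from the spiro oxygen to the lactone carbonyl are cut, leading to cis cyclohexenone 14, methyl propiolate 15 and methanol 16. The forward reaction has to add a propiolate anion to an enolisable β,γ-unsaturated ketone from the face opposite the two cis substituents, then add methoxide and lactonise. Compound 14 carries a triisopropylsilyl ether because its synthesis passes through a carbanion close to the oxygen.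

**Cyclohexenone.** 14 comes from cyclohexenol 13, and 13 from diene 12 by ring-closing metathesis at the trisubstituted alkene. 12 is cut between the carbinol carbon and the chain-bearing carbon into aldehyde 7 and allylborane 11 (from silyl ether 9 of pentenol 8). The C-methyl centre of 7 comes from conjugate addition of 4 to imide 3 (from 1 and 2) through 5 and 6.

**Thiolane.** In 52 the formyl group is traced to the nitromethyl group of 50 (Nef reaction, then equilibration at C4 through 51). The C2–C(α) bond of 50 is cut to S,O-acetal 46 and ketene acetal 49 (from 47 through 48). 46 is the cyclised form of the mercapto aldehyde hidden in 45, and 45 is cut at C3–C4 into aldehyde 38 and nitroalkene 44 (from 39, 40 and 42 through 41 and 43). Only C3 needs reagent control; C2 follows from attack anti to the neighbours and C4 from thermodynamics.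

**Chain.** Aldehyde 38 comes from amide 37, which is cut at the isolated E-alkene into aldehyde 36 and sulfone 32 (Julia–Kocienski olefination). 36 comes from commercial hemiester 33 through lactone 34 and hydroxy amide 35, which supplies the exocyclic C-methyl centre. 32 comes from aldehyde 26 (from 24 and 25) by allylboration with 27, then 28, 29, 30 and 31; this sets the isolated carbinol.

## Alternatives that were turned down

**Alternative 1:** The bond between the exocyclic C-methyl carbon and the neighbouring allylic CH2 is cut, with the methyl group traced back to a carboxyl group. The forward key step is an Ireland–Claisen rearrangement inside a macrocyclic allylic ester: its silyl ketene acetal forms the C–C bond, the E-alkene and the carbocycle at once and gives acid A1. In its favour, macrolactonisation is a dependable ring closure, and the sigmatropic shift fixes the alkene geometry and transfers chirality through an ordered transition state. Against it, the chair-or-boat preference and the enolate geometry are hard to predict inside a large ring, and the enolate must be formed on a substrate that already carries the tetronate and the thiolane. The carboxyl group of A1 must then be degraded to a methyl group over several late steps, an extra carbinol centre must be made only to be consumed, and the keto acid is still a protected diol that needs a late selective oxidation. On alkene geometry and on forming ring and C–C bond in one event this alternative is stronger than the Stille closure of 54. The chosen strategy instead tests the hardest centre, the spiro carbon, on the small ketone 14, and takes the C-methyl centre from hemiester 33 with no degradation.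

**Alternative 2:** The tetronate C3–C4 bond is cut, which leads back to a ring-expanded lactone in which the spiro oxygen is acylated by the β-keto acid chain and the spiro carbon bears a methyl ester. The forward key step is a transannular Dieckmann condensation with a strong alkoxide base; it closes the tetronate, contracts the lactone to the carbocycle and gives A2. In its favour, A2 is already a free 3-acyltetronic acid, so the O-methyl ether, the carbinol oxidation at the acyl carbon and the demethylation (steps 36 and 38 here) are not needed, and the Dieckmann route to acyltetronic acids is classical. Against it, the tertiary α-hydroxy ester on the cyclohexene poses the same facial problem at the same ketone, the macrolactonisation has to acylate a hindered tertiary alcohol, and strong base meets a substrate with an enolisable thiolane C4. The decisive step also comes at the very end. On endgame economy this alternative is stronger. The chosen strategy places its risk at step 9 of the route and builds the tetronate before any valuable fragment is attached.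

**Alternative 3:** The thiolane C2–C3 and C4–C5 bonds are cut. The forward key step is the cycloaddition of an ester-substituted thiocarbonyl ylide, released by fluoride, to an E-enoate bearing the C-methyl side chain; it gives thiolane diester A3. In its favour, one step builds the ring with the C3/C4 trans relationship taken from the alkene geometry, against seven steps from 38 to 52 here, so it is clearly stronger on step count for this ring. Against it, three selectivities are decided at once: the orientation of the unsymmetrical ylide, endo or exo at C2, and the face of the enoate, which is controlled only by the allylic methyl centre. The C2 ester of A3 must still be extended by one carbon to the keto acid, and the tactic does nothing for the spiro carbon or the macrocycle. The chosen route sets C3 by a catalyst and C2 and C4 by steric approach and equilibration, and spends its key step on the quaternary centre.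

Key step: step 9

Assumption: the diisopinocampheylborane reagents derived from (+)-α-pinene deliver the allyl group to the Si face of an unbranched aliphatic aldehyde, as in simple allyl and crotyl transfers; steps 6 and 15 rely on this sense.

Assumption: centres that are later oxidised or ionised (C2 of 46, the silyloxy-bearing carbon of 50 to 55, the carbinol carbon of 54 to 56) are carried as epimer mixtures, so their SMILES bear no descriptor there.

## Route

Step 1
Reactants: 1 4-benzyl-1,3-oxazolidin-2-one, of the enantiomeric series that leads to (R)-6; 2 (E)-but-2-enoyl chloride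
Product: 3 4-benzyl-3-[(E)-but-2-enoyl]-1,3-oxazolidin-2-one
Conditions: n-BuLi, THF, −78 °C; then 2, −78 → 0 °C
Reagents that add atoms: none
Why: N-acylation of the lithiated oxazolidinone with the acid chloride is the standard way to attach an enoyl group to this auxiliary; no stereocentre is formed.

Step 2
Reactants: 3 crotonyl imide; 4 isopropenylmagnesium bromide
Product: 5 4-benzyl-3-[(R)-3,4-dimethylpent-4-enoyl]-1,3-oxazolidin-2-one
Conditions: CuBr·SMe2, THF/Me2S, −78 → −20 °C; NH4Cl (aq.)
Reagents that add atoms: none
Why: Auxiliary-controlled conjugate addition of a Grignard-derived organocopper reagent: magnesium chelates both imide carbonyls, the enoyl group lies s-cis, and the isopropenyl group enters the β-carbon from the face away from the benzyl group; the auxiliary enantiomer is chosen to give the (R)-centre that becomes the ring C-methyl carbon.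

Step 3
Reactants: 5 dimethylpentenoyl imide
Product: 6 (R)-3,4-dimethylpent-4-en-1-ol
Conditions: LiBH4, H2O (1 equiv), Et2O, 0 °C
Reagents that add atoms: none
Why: Reductive cleavage of the N-acyloxazolidinone gives the primary alcohol and returns the auxiliary; the alkene is inert and the stereocentre is β to the carbonyl, so it cannot epimerise.

Step 4
Reactants: 6 (R)-3,4-dimethylpent-4-en-1-ol
Product: 7 (R)-3,4-dimethylpent-4-enal
Conditions: Dess–Martin periodinane, NaHCO3, CH2Cl2, 0 °C; used as a solution
Reagents that add atoms: none
Why: Dess–Martin oxidation under bicarbonate buffer; the stereocentre is not α to the carbonyl, and the volatile aldehyde is carried forward without concentration.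

Step 5
Reactants: 8 pent-4-en-1-ol
Product: 9 triisopropyl(pent-4-en-1-yloxy)silane
Conditions: iPr3SiCl, imidazole, DMF, rt
Reagents that add atoms: triisopropylsilyl chloride, CC(C)[Si](Cl)(C(C)C)C(C)C
Why: Silylation of a primary alcohol; the bulky triisopropylsilyl group is chosen because step 6 makes a carbanion three atoms from the oxygen, where a 1,4 shift of a smaller silyl group from oxygen to carbon would be the likely side reaction.

Step 6
Reactants: 9 triisopropyl(pent-4-en-1-yloxy)silane; 7 (R)-3,4-dimethylpent-4-enal
Product: 12 (3R,4R,6R)-6,7-dimethyl-3-[2-(triisopropylsilyloxy)ethyl]octa-1,7-dien-4-ol, via Z-allylpotassium 10 (not isolated), via Z-allylborane 11 (not isolated)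
Conditions: n-BuLi, KOtBu, THF, −78 → −50 °C; (−)-B-methoxydiisopinocampheylborane, −78 °C; BF3·OEt2; 7, −78 °C; NaOH, H2O2
Reagents that add atoms: none
Why: Metallation of the terminal alkene gives an allylpotassium that settles in the Z (endo) form and is borylated at the unsubstituted terminus; the Z γ-alkyl allylborane adds to the aldehyde through a closed chair transition state, which gives the syn adduct, and the isopinocampheyl groups direct attack to the Si face, so the chain-bearing carbon is formed (R). This is the γ-alkyl variant of asymmetric crotylboration; the carbinol centre is removed in step 8.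

Step 7
Reactants: 12 diene alcohol
Product: 13 (1R,2R,5R)-4,5-dimethyl-2-[2-(triisopropylsilyloxy)ethyl]cyclohex-3-en-1-ol
Conditions: second-generation Grubbs catalyst (5 mol%), CH2Cl2, 40 °C
Reagents that add atoms: none
Why: Ring-closing metathesis between the vinyl group and the 1,1-disubstituted alkene closes the six-membered ring as the trisubstituted cyclohexene and releases ethene; no stereocentre is touched.

Step 8
Reactants: 13 cyclohexenol
Product: 14 (2R,5R)-4,5-dimethyl-2-[2-(triisopropylsilyloxy)ethyl]cyclohex-3-en-1-one (cis)
Conditions: Dess–Martin periodinane, NaHCO3, CH2Cl2, 0 °C; used at once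
Reagents that add atoms: none
Why: Dess–Martin oxidation under buffered, non-basic conditions gives the β,γ-unsaturated ketone; low temperature and immediate use protect the doubly activated α-centre from epimerisation and the alkene from moving into conjugation.

Step 9
Reactants: 14 cis cyclohexenone; 15 methyl propiolate; 16 methanol
Product: 19 (5S,6R,9R)-4-methoxy-8,9-dimethyl-6-[2-(triisopropylsilyloxy)ethyl]-1-oxaspiro[4.5]deca-3,7-dien-2-one, via hydroxy ynoate 17 (not isolated), via methoxy enoate 18 (not isolated)
Conditions: 15, LiN(iPr)2, THF, −78 °C; CeCl3, −78 °C; 14, −78 °C; then NaOMe, MeOH, 0 °C → rt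
Reagents that add atoms: none
Why: The cerium acetylide of 15 adds to the carbonyl of 14, forming the bond from the future spiro carbon to the future enol carbon and giving tertiary alcohol 17. Methoxide then adds to the β-carbon of the ynoate to give 18, whose E and Z forms interconvert under the basic conditions; the tertiary oxygen attacks the ester carbonyl of the Z form, a 5-exo-trig acyl substitution that closes the butenolide and expels methoxide. The closest known reaction type is the addition of metallated alkyl propiolates to ketones followed by alkoxide conjugate addition and lactonisation to 4-alkoxy-2(5H)-furanones. The one new stereocentre, the spiro carbon, is set by the substrate: the C2 chain and the C5 methyl group of 14 are cis, in either half-chair one of them is pseudoaxial on that face, and the acetylide therefore enters from the opposite face, which leaves the new oxygen cis to the chain as in 60. The step needs 1,2-addition to win over proton transfer from the α-carbon, which is both α to the carbonyl and allylic; the low basicity of the organocerium reagent secures this. It also needs methoxide to attack the β-carbon only, which the polarisation of the ynoate secures. The silyl ether and the ring alkene are inert to both stages.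

Step 10
Reactants: 19 silyl ether
Product: 20 (5S,6R,9R)-6-(2-hydroxyethyl)-4-methoxy-8,9-dimethyl-1-oxaspiro[4.5]deca-3,7-dien-2-one
Conditions: Bu4NF, THF, 0 °C → rt
Reagents that add atoms: none
Why: Fluoride cleaves the primary silyl ether; the methyl tetronate is a vinylogous carbonate and is stable to fluoride at this temperature.

Step 11
Reactants: 20 primary alcohol
Product: 21 2-[(5S,6R,9R)-4-methoxy-8,9-dimethyl-2-oxo-1-oxaspiro[4.5]deca-3,7-dien-6-yl]acetaldehyde
Conditions: Dess–Martin periodinane, NaHCO3, CH2Cl2, 0 °C → rt
Reagents that add atoms: none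
Why: Dess–Martin oxidation of the primary alcohol; the formyl group is two carbons from the ring stereocentre, so nothing can epimerise.

Step 12
Reactants: 21 aldehyde
Product: 22 (5S,6R,9R)-6-[(E)-3-iodoprop-2-en-1-yl]-4-methoxy-8,9-dimethyl-1-oxaspiro[4.5]deca-3,7-dien-2-one
Conditions: CrCl2, CHI3, dioxane/THF (6:1), 0 °C → rt
Reagents that add atoms: iodoform, IC(I)I
Why: Takai olefination: the geminal dichromium species from iodoform adds to the aldehyde and eliminates to the E-alkenyl iodide; CrCl2 does not touch the butenolide, and the dioxane-rich solvent favours the E isomer.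

Step 13
Reactants: 22 alkenyl iodide
Product: 23 (5S,6R,9R)-4-methoxy-8,9-dimethyl-6-[(E)-3-(trimethylstannyl)prop-2-en-1-yl]-1-oxaspiro[4.5]deca-3,7-dien-2-one
Conditions: Me3SnSnMe3, Pd(PPh3)4, toluene, 80 °C
Reagents that add atoms: hexamethylditin, C[Sn](C)(C)[Sn](C)(C)C
Why: Palladium-catalysed iodine-to-tin exchange (oxidative addition, transmetalation, reductive elimination) retains the alkene geometry; the stannane is placed on this fragment because it tolerates the lithium amide of step 33, while the acid-stable iodide is kept for the other fragment.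

Step 14
Reactants: 24 acrolein; 25 1-phenyl-1H-tetrazole-5-thiol
Product: 26 3-[(1-phenyl-1H-tetrazol-5-yl)sulfanyl]propanal
Conditions: Et3N (cat.), CH2Cl2, 0 °C
Reagents that add atoms: none
Why: Base-catalysed thia-Michael addition of the soft thiolate to acrolein; at 0 °C the kinetically formed S-adduct is expected.

Step 15
Reactants: 26 sulfanyl propanal; 27 (−)-B-allyldiisopinocampheylborane
Product: 28 (S)-1-[(1-phenyl-1H-tetrazol-5-yl)sulfanyl]hex-5-en-3-ol
Conditions: Et2O, −78 °C; then HOCH2CH2NH2
Reagents that add atoms: none
Why: Asymmetric allylboration through a closed chair transition state; allyl transfer to the Si face sets the isolated carbinol with the configuration of 60 (the descriptor is S here because the sulfur-bearing branch ranks higher). The ethanolamine work-up avoids peroxide, which would partly oxidise the sulfide.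

Step 16
Reactants: 28 homoallylic alcohol
Product: 29 5-{[(S)-3-(tert-butyldimethylsilyloxy)hex-5-en-1-yl]sulfanyl}-1-phenyl-1H-tetrazole
Conditions: tBuMe2SiCl, imidazole, DMF, rt
Reagents that add atoms: tert-butyldimethylsilyl chloride, CC(C)(C)[Si](C)(C)Cl
Why: Silylation of the secondary alcohol; this ether has to outlast the acid of steps 28 and 31 and the selective desilylation of step 35.

Step 17
Reactants: 29 sulfide
Product: 30 5-{[(S)-3-(tert-butyldimethylsilyloxy)hex-5-en-1-yl]sulfonyl}-1-phenyl-1H-tetrazole
Conditions: (NH4)6Mo7O24·4H2O (cat.), H2O2 (30% aq.), EtOH, 0 °C → rt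
Reagents that add atoms: hydrogen peroxide, OO
Why: Molybdate-catalysed peroxide oxidation takes the heteroaryl sulfide to the sulfone; an isolated terminal alkene is not epoxidised by this system.

Step 18
Reactants: 30 sulfone
Product: 31 (S)-3-(tert-butyldimethylsilyloxy)-5-[(1-phenyl-1H-tetrazol-5-yl)sulfonyl]pentanal
Conditions: O3, CH2Cl2, −78 °C; then PPh3
Reagents that add atoms: ozone, [O-][O+]=O
Why: Ozonolysis with reductive work-up shortens the chain by one carbon; the β-silyloxy aldehyde is taken on without chromatography because it can lose silanol.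

Step 19
Reactants: 31 aldehyde
Product: 32 5-{[(3S,5E)-3-(tert-butyldimethylsilyloxy)-6-iodohex-5-en-1-yl]sulfonyl}-1-phenyl-1H-tetrazole
Conditions: CrCl2, CHI3, dioxane/THF (6:1), 0 °C → rt
Reagents that add atoms: iodoform, IC(I)I
Why: Takai olefination as in step 12 gives the E-alkenyl iodide; the weakly reducing CrCl2 should leave the tetrazolyl sulfone intact.

Step 20
Reactants: 33 (R)-5-methoxy-3-methyl-5-oxopentanoic acid
Product: 34 (S)-4-methyltetrahydro-2H-pyran-2-one
Conditions: LiOH (1 equiv); LiBH4, THF, 50 °C; then HCl (aq.)
Reagents that add atoms: none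
Why: Borohydride reduces the ester but not the lithium carboxylate, and acid closes the δ-lactone. Reducing this terminus turns the commercial (R)-hemiester into the lactone in which the methyl-bearing carbon has the sense needed in 60.

Step 21
Reactants: 34 lactone
Product: 35 (S)-5-hydroxy-N-methoxy-N,3-dimethylpentanamide
Conditions: MeNH(OMe)·HCl, AlMe3, CH2Cl2, 0 °C → rt
Reagents that add atoms: N,O-dimethylhydroxylamine hydrochloride, CNOC.Cl
Why: Aminolysis by the aluminium amide opens the lactone to the N-methoxy-N-methylamide and frees the primary alcohol; the amide is a stable placeholder for the aldehyde of step 24.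

Step 22
Reactants: 35 hydroxy amide
Product: 36 (S)-N-methoxy-N,3-dimethyl-5-oxopentanamide
Conditions: Dess–Martin periodinane, NaHCO3, CH2Cl2, 0 °C → rt
Reagents that add atoms: none
Why: Dess–Martin oxidation of the primary alcohol; the stereocentre is β to the new carbonyl and is not at risk.

Step 23
Reactants: 36 aldehyde amide; 32 sulfone
Product: 37 (3S,5E,8R,10E)-8-(tert-butyldimethylsilyloxy)-11-iodo-N-methoxy-N,3-dimethylundeca-5,10-dienamide
Conditions: KN(SiMe3)2, DME, −78 °C → rt (base added to the mixture)
Reagents that add atoms: none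
Why: Julia–Kocienski olefination: the sulfonyl carbanion adds to the aldehyde, the alkoxide transfers the tetrazole by Smiles rearrangement, and loss of SO2 and tetrazolate gives the alkene; unbranched partners, the potassium counter-ion and DME favour the E isomer.

Step 24
Reactants: 37 dienamide
Product: 38 (3S,5E,8R,10E)-8-(tert-butyldimethylsilyloxy)-11-iodo-3-methylundeca-5,10-dienal
Conditions: iBu2AlH, THF, −78 °C; KNaC4H4O6 (aq.)
Reagents that add atoms: none
Why: The N-methoxy-N-methylamide is reduced to a chelated hemiaminal that releases the aldehyde only on work-up, so over-reduction is avoided; the alkenyl iodide and the silyl ether are inert.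

Step 25
Reactants: 39 triphenylmethanethiol; 40 chloroacetaldehyde
Product: 41 2-(tritylsulfanyl)acetaldehyde
Conditions: Et3N, THF/H2O, 0 °C
Reagents that add atoms: none
Why: SN2 displacement of the activated chloride by the thiolate; the trityl group masks sulfur through the next two steps.

Step 26
Reactants: 41 2-(tritylsulfanyl)acetaldehyde; 42 nitromethane
Product: 44 (E)-1-nitro-3-(tritylsulfanyl)prop-1-ene, via nitro alcohol 43 (not isolated)
Conditions: 42, Et3N (cat.), THF, 0 °C; then MeSO2Cl, iPr2NEt, CH2Cl2, −40 → 0 °C
Reagents that add atoms: none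
Why: Henry reaction followed by elimination through the mesylate gives the conjugated E-nitroalkene; the hindered base and low temperature limit migration of the double bond toward sulfur.

Step 27
Reactants: 38 dienal; 44 nitroalkene
Product: 45 (2S,3S)-2-[(2S,4E,7R,9E)-7-(tert-butyldimethylsilyloxy)-10-iododeca-4,9-dien-2-yl]-4-nitro-3-[(tritylsulfanyl)methyl]butanal
Conditions: (R)-2-[diphenyl(trimethylsilyloxy)methyl]pyrrolidine (10 mol%), 4-nitrophenol (10 mol%), toluene, 0 °C
Reagents that add atoms: none
Why: Enamine-mediated Michael addition: the diarylprolinol silyl ether forms the E-enamine of 38, its bulky group blocks one face, and the nitroalkene is attacked through the usual synclinal transition state. The (R)-catalyst sets thiolane C3 as in 60; the neighbouring centre forms syn, which is the wrong sense for C4 and is corrected in step 32.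

Step 28
Reactants: 45 nitro aldehyde
Product: 46 (3S,4S)-3-[(2S,4E,7R,9E)-7-(tert-butyldimethylsilyloxy)-10-iododeca-4,9-dien-2-yl]-2-methoxy-4-(nitromethyl)thiolane (both C2 epimers)
Conditions: CF3CO2H (5%), MeOH/CH2Cl2 (1:4), 0 °C
Reagents that add atoms: methanol, CO
Why: Acid ionises the S–trityl bond and methanol traps the trityl cation; the freed thiol closes onto the aldehyde to the five-membered hemithioacetal, which acid and methanol convert into the cyclic S,O-acetal. The secondary silyl ether and the nitro group tolerate brief dilute acid.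

Step 29
Reactants: 47 methyl glycolate
Product: 48 methyl 2-(triethylsilyloxy)acetate
Conditions: Et3SiCl, imidazole, CH2Cl2, 0 °C
Reagents that add atoms: chlorotriethylsilane, CC[Si](Cl)(CC)CC
Why: Silylation of the primary alcohol; the triethylsilyl group is the one later removed selectively in step 35.

Step 30
Reactants: 48 silyloxy ester
Product: 49 1-methoxy-2-(triethylsilyloxy)-1-(trimethylsilyloxy)ethene (either geometry)
Conditions: LiN(iPr)2, THF, −78 °C; Me3SiCl
Reagents that add atoms: chlorotrimethylsilane, C[Si](C)(C)Cl
Why: Kinetic enolate formation and O-silylation give the silyl ketene acetal; its geometry does not matter because the carbon it delivers ends as a ketone.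

Step 31
Reactants: 46 S,O-acetal; 49 silyl ketene acetal
Product: 50 methyl 2-{(2S,3S,4S)-3-[(2S,4E,7R,9E)-7-(tert-butyldimethylsilyloxy)-10-iododeca-4,9-dien-2-yl]-4-(nitromethyl)thiolan-2-yl}-2-(triethylsilyloxy)acetate
Conditions: Me3SiOTf (0.2 equiv), CH2Cl2, −78 °C
Reagents that add atoms: none
Why: The Lewis acid ionises the S,O-acetal to a cyclic thionium ion, which the silyl ketene acetal attacks at C2, a Mukaiyama-type addition to a sulfur-stabilised cation. Both neighbouring substituents lie on one face of the ring, so attack from the other face sets C2 trans to the C3 chain; the silyloxy-bearing carbon forms as a mixture.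

Step 32
Reactants: 50 nitromethyl thiolane
Product: 52 methyl 2-{(2S,3S,4R)-3-[(2S,4E,7R,9E)-7-(tert-butyldimethylsilyloxy)-10-iododeca-4,9-dien-2-yl]-4-formylthiolan-2-yl}-2-(triethylsilyloxy)acetate, via cis aldehyde 51 (not isolated)
Conditions: NaOMe, MeOH, 0 °C; TiCl3 (aq.), NH4OAc, THF, 0 °C → rt; then DBU (cat.), CH2Cl2, rt
Reagents that add atoms: water, O
Why: Nef reaction in its reductive form: the nitronate is reduced by trivalent titanium to the imine, which hydrolyses to the aldehyde with no oxidant, so the sulfide is safe. C4 is now enolisable, and base equilibrates the cis aldehyde to the all-trans thiolane.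

Step 33
Reactants: 23 stannyl spirotetronate; 52 thiolane aldehyde
Product: 54 methyl 2-{(2S,3S,4R)-3-[(2S,4E,7R,9E)-7-(tert-butyldimethylsilyloxy)-10-iododeca-4,9-dien-2-yl]-4-[hydroxy{(5S,6R,9R)-4-methoxy-8,9-dimethyl-2-oxo-6-[(E)-3-(trimethylstannyl)prop-2-en-1-yl]-1-oxaspiro[4.5]deca-3,7-dien-3-yl}methyl]thiolan-2-yl}-2-(triethylsilyloxy)acetate, via 3-lithiotetronate 53 (not isolated)
Conditions: 23, LiN(iPr)2, THF, −78 °C; then 52, −78 °C; NH4Cl (aq.)
Reagents that add atoms: none
Why: The amide base removes the only acidic vinylic proton of the methyl tetronate (C3, between the lactone carbonyl and the enol ether), and the vinyllithium adds to the aldehyde faster than to the hindered α-silyloxy ester. The new carbinol centre forms as a mixture and is removed in step 36.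

Step 34
Reactants: 54 seco stannane iodide
Product: 55 macrocyclic carbinol (19-membered ring with the E,E-diene closed; methyl tetronate, free carbinol, triethylsilyloxy methyl ester, tert-butyldimethylsilyl ether)
Conditions: Pd2(dba)3, AsPh3, DMF, 40 °C, 1 mM
Reagents that add atoms: none
Why: Intramolecular Stille coupling at high dilution joins the two E-alkenyl termini with retention at both, which gives the E,E-diene and the 19-membered ring; zerovalent palladium with AsPh3 tolerates the sulfide, the free alcohol and the silyl ethers.

Step 35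
Reactants: 55 macrocyclic carbinol
Product: 56 macrocyclic diol (triethylsilyl group removed)
Conditions: HF·pyridine, pyridine, THF, 0 °C
Reagents that add atoms: none
Why: Buffered HF·pyridine removes the triethylsilyl group much faster than the secondary tert-butyldimethylsilyl group; protic acid is avoided because the carbinol next to the enol ether could solvolyse.

Step 36
Reactants: 56 macrocyclic diol
Product: 57 macrocyclic diketone (3-acyl methyl tetronate and α-keto methyl ester)
Conditions: Dess–Martin periodinane (excess), NaHCO3, CH2Cl2, 0 °C → rt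
Reagents that add atoms: none
Why: One Dess–Martin oxidation converts both secondary alcohols; the buffered periodinane does not oxidise a dialkyl sulfide, and the chain carbinol is still silylated.

Step 37
Reactants: 57 macrocyclic diketone
Product: 58 desilylated diketone (chain carbinol free)
Conditions: HF (48% aq.), MeCN, 0 °C
Reagents that add atoms: none
Why: Aqueous HF in acetonitrile cleaves the secondary silyl ether; the methyl tetronate, the α-keto ester and the alkenes are stable to it.

Step 38
Reactants: 58 desilylated diketone
Product: 59 methyl ester of 60 (free 3-acyltetronic acid)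
Conditions: LiCl, DMSO, 50 °C; dilute HCl work-up
Reagents that add atoms: none
Why: Chloride attacks the O-methyl group in an SN2 reaction; the 3-acyl group makes the tetronate an excellent leaving group, so demethylation occurs under mild conditions. If the α-keto methyl ester is cleaved as well, step 39 becomes a simple acidification.

Step 39
Reactants: 59 methyl ester
Product: 60 CNP0224658.3
Conditions: LiOH, THF/H2O, 0 °C; then HCl (aq.) to pH 3
Reagents that add atoms: lithium hydroxide, [Li+].[OH-]
Why: The α-keto ester is highly electrophilic and is saponified at 0 °C. Thiolane C2 and C4 can enolise here, but the all-trans arrangement is the thermodynamic one, so any equilibration converges on 60.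

## Compound list

1 | 4-benzyl-1,3-oxazolidin-2-one (one enantiomer; configuration of the auxiliary not encoded in the SMILES of 1, 3 and 5) | O=C1NC(Cc2ccccc2)CO1 | starting material
2 | (E)-but-2-enoyl chloride | C/C=C/C(=O)Cl | starting material
3 | 4-benzyl-3-[(E)-but-2-enoyl]-1,3-oxazolidin-2-one | C/C=C/C(=O)N1C(Cc2ccccc2)COC1=O | intermediate
4 | isopropenylmagnesium bromide | CC(=C)[Mg]Br | starting material
5 | 4-benzyl-3-[(R)-3,4-dimethylpent-4-enoyl]-1,3-oxazolidin-2-one | C=C(C)[C@H](C)CC(=O)N1C(Cc2ccccc2)COC1=O | intermediate
6 | (R)-3,4-dimethylpent-4-en-1-ol | C=C(C)[C@H](C)CCO | intermediate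
7 | (R)-3,4-dimethylpent-4-enal | C=C(C)[C@H](C)CC=O | intermediate
8 | pent-4-en-1-ol | C=CCCCO | starting material
9 | triisopropyl(pent-4-en-1-yloxy)silane | C=CCCCO[Si](C(C)C)(C(C)C)C(C)C | intermediate
10 | potassium (Z)-5-(triisopropylsilyloxy)pent-2-en-1-ide | [K+].[CH2-]/C=C\CCO[Si](C(C)C)(C(C)C)C(C)C | intermediate
11 | [(Z)-5-(triisopropylsilyloxy)pent-2-en-1-yl]bis[(1R,2S,3R,5R)-isopinocampheyl]borane | C(/C=C\CCO[Si](C(C)C)(C(C)C)C(C)C)B([C@@H]1C[C@@H]2C[C@H]([C@H]1C)C2(C)C)[C@@H]1C[C@@H]2C[C@H]([C@H]1C)C2(C)C | intermediate
12 | (3R,4R,6R)-6,7-dimethyl-3-[2-(triisopropylsilyloxy)ethyl]octa-1,7-dien-4-ol | C=C[C@@H](CCO[Si](C(C)C)(C(C)C)C(C)C)[C@H](O)C[C@@H](C)C(C)=C | intermediate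
13 | (1R,2R,5R)-4,5-dimethyl-2-[2-(triisopropylsilyloxy)ethyl]cyclohex-3-en-1-ol | CC1=C[C@@H](CCO[Si](C(C)C)(C(C)C)C(C)C)[C@H](O)C[C@H]1C | intermediate
14 | (2R,5R)-4,5-dimethyl-2-[2-(triisopropylsilyloxy)ethyl]cyclohex-3-en-1-one | CC1=C[C@@H](CCO[Si](C(C)C)(C(C)C)C(C)C)C(=O)C[C@H]1C | intermediate
15 | methyl propiolate | C#CC(=O)OC | starting material
16 | methanol | CO | starting material
17 | methyl 3-{(1S,2R,5R)-1-hydroxy-4,5-dimethyl-2-[2-(triisopropylsilyloxy)ethyl]cyclohex-3-en-1-yl}prop-2-ynoate | CC1=C[C@@H](CCO[Si](C(C)C)(C(C)C)C(C)C)[C@](O)(C#CC(=O)OC)C[C@H]1C | intermediate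
18 | methyl 3-{(1S,2R,5R)-1-hydroxy-4,5-dimethyl-2-[2-(triisopropylsilyloxy)ethyl]cyclohex-3-en-1-yl}-3-methoxyprop-2-enoate (either geometry) | CC1=C[C@@H](CCO[Si](C(C)C)(C(C)C)C(C)C)[C@](O)(C(OC)=CC(=O)OC)C[C@H]1C | intermediate
19 | (5S,6R,9R)-4-methoxy-8,9-dimethyl-6-[2-(triisopropylsilyloxy)ethyl]-1-oxaspiro[4.5]deca-3,7-dien-2-one | CC1=C[C@@H](CCO[Si](C(C)C)(C(C)C)C(C)C)[C@]2(C[C@H]1C)OC(=O)C=C2OC | intermediate
20 | (5S,6R,9R)-6-(2-hydroxyethyl)-4-methoxy-8,9-dimethyl-1-oxaspiro[4.5]deca-3,7-dien-2-one | CC1=C[C@@H](CCO)[C@]2(C[C@H]1C)OC(=O)C=C2OC | intermediate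
21 | 2-[(5S,6R,9R)-4-methoxy-8,9-dimethyl-2-oxo-1-oxaspiro[4.5]deca-3,7-dien-6-yl]acetaldehyde | CC1=C[C@@H](CC=O)[C@]2(C[C@H]1C)OC(=O)C=C2OC | intermediate
22 | (5S,6R,9R)-6-[(E)-3-iodoprop-2-en-1-yl]-4-methoxy-8,9-dimethyl-1-oxaspiro[4.5]deca-3,7-dien-2-one | CC1=C[C@@H](C/C=C/I)[C@]2(C[C@H]1C)OC(=O)C=C2OC | intermediate
23 | (5S,6R,9R)-4-methoxy-8,9-dimethyl-6-[(E)-3-(trimethylstannyl)prop-2-en-1-yl]-1-oxaspiro[4.5]deca-3,7-dien-2-one | CC1=C[C@@H](C/C=C/[Sn](C)(C)C)[C@]2(C[C@H]1C)OC(=O)C=C2OC | intermediate
24 | acrolein | C=CC=O | starting material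
25 | 1-phenyl-1H-tetrazole-5-thiol | Sc1nnnn1-c1ccccc1 | starting material
26 | 3-[(1-phenyl-1H-tetrazol-5-yl)sulfanyl]propanal | O=CCCSc1nnnn1-c1ccccc1 | intermediate
27 | (−)-B-allyldiisopinocampheylborane (isopinocampheyl groups from (+)-α-pinene) | C=CCB([C@@H]1C[C@@H]2C[C@H]([C@H]1C)C2(C)C)[C@@H]1C[C@@H]2C[C@H]([C@H]1C)C2(C)C | starting material
28 | (S)-1-[(1-phenyl-1H-tetrazol-5-yl)sulfanyl]hex-5-en-3-ol | C=CC[C@H](O)CCSc1nnnn1-c1ccccc1 | intermediate
29 | 5-{[(S)-3-(tert-butyldimethylsilyloxy)hex-5-en-1-yl]sulfanyl}-1-phenyl-1H-tetrazole | C=CC[C@H](O[Si](C)(C)C(C)(C)C)CCSc1nnnn1-c1ccccc1 | intermediate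
30 | 5-{[(S)-3-(tert-butyldimethylsilyloxy)hex-5-en-1-yl]sulfonyl}-1-phenyl-1H-tetrazole | C=CC[C@H](O[Si](C)(C)C(C)(C)C)CCS(=O)(=O)c1nnnn1-c1ccccc1 | intermediate
31 | (S)-3-(tert-butyldimethylsilyloxy)-5-[(1-phenyl-1H-tetrazol-5-yl)sulfonyl]pentanal | O=CC[C@H](O[Si](C)(C)C(C)(C)C)CCS(=O)(=O)c1nnnn1-c1ccccc1 | intermediate
32 | 5-{[(3S,5E)-3-(tert-butyldimethylsilyloxy)-6-iodohex-5-en-1-yl]sulfonyl}-1-phenyl-1H-tetrazole | I/C=C/C[C@H](O[Si](C)(C)C(C)(C)C)CCS(=O)(=O)c1nnnn1-c1ccccc1 | intermediate
33 | (R)-5-methoxy-3-methyl-5-oxopentanoic acid (methyl hydrogen (R)-3-methylglutarate) | OC(=O)C[C@@H](C)CC(=O)OC | starting material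
34 | (S)-4-methyltetrahydro-2H-pyran-2-one | O=C1C[C@@H](C)CCO1 | intermediate
35 | (S)-5-hydroxy-N-methoxy-N,3-dimethylpentanamide | OCC[C@H](C)CC(=O)N(C)OC | intermediate
36 | (S)-N-methoxy-N,3-dimethyl-5-oxopentanamide | O=CC[C@H](C)CC(=O)N(C)OC | intermediate
37 | (3S,5E,8R,10E)-8-(tert-butyldimethylsilyloxy)-11-iodo-N-methoxy-N,3-dimethylundeca-5,10-dienamide | I/C=C/C[C@H](O[Si](C)(C)C(C)(C)C)C/C=C/C[C@H](C)CC(=O)N(C)OC | intermediate
38 | (3S,5E,8R,10E)-8-(tert-butyldimethylsilyloxy)-11-iodo-3-methylundeca-5,10-dienal | I/C=C/C[C@H](O[Si](C)(C)C(C)(C)C)C/C=C/C[C@H](C)CC=O | intermediate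
39 | triphenylmethanethiol | SC(c1ccccc1)(c1ccccc1)c1ccccc1 | starting material
40 | chloroacetaldehyde | ClCC=O | starting material
41 | 2-(tritylsulfanyl)acetaldehyde | O=CCSC(c1ccccc1)(c1ccccc1)c1ccccc1 | intermediate
42 | nitromethane | C[N+](=O)[O-] | starting material
43 | 1-nitro-3-(tritylsulfanyl)propan-2-ol | [O-][N+](=O)CC(O)CSC(c1ccccc1)(c1ccccc1)c1ccccc1 | intermediate
44 | (E)-1-nitro-3-(tritylsulfanyl)prop-1-ene | [O-][N+](=O)/C=C/CSC(c1ccccc1)(c1ccccc1)c1ccccc1 | intermediate
45 | (2S,3S)-2-[(2S,4E,7R,9E)-7-(tert-butyldimethylsilyloxy)-10-iododeca-4,9-dien-2-yl]-4-nitro-3-[(tritylsulfanyl)methyl]butanal | I/C=C/C[C@H](O[Si](C)(C)C(C)(C)C)C/C=C/C[C@H](C)[C@@H]([C@H](CSC(c1ccccc1)(c1ccccc1)c1ccccc1)C[N+](=O)[O-])C=O | intermediate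
46 | (3S,4S)-3-[(2S,4E,7R,9E)-7-(tert-butyldimethylsilyloxy)-10-iododeca-4,9-dien-2-yl]-2-methoxy-4-(nitromethyl)thiolane, 3,4-cis, both C2 epimers | I/C=C/C[C@H](O[Si](C)(C)C(C)(C)C)C/C=C/C[C@H](C)[C@@H]1C(OC)SC[C@@H]1C[N+](=O)[O-] | intermediate
47 | methyl glycolate | COC(=O)CO | starting material
48 | methyl 2-(triethylsilyloxy)acetate | COC(=O)CO[Si](CC)(CC)CC | intermediate
49 | 1-methoxy-2-(triethylsilyloxy)-1-(trimethylsilyloxy)ethene, either geometry | COC(O[Si](C)(C)C)=CO[Si](CC)(CC)CC | intermediate
50 | methyl 2-{(2S,3S,4S)-3-[(2S,4E,7R,9E)-7-(tert-butyldimethylsilyloxy)-10-iododeca-4,9-dien-2-yl]-4-(nitromethyl)thiolan-2-yl}-2-(triethylsilyloxy)acetate, 2,3-trans-3,4-cis, both epimers at the silyloxy carbon | I/C=C/C[C@H](O[Si](C)(C)C(C)(C)C)C/C=C/C[C@H](C)[C@@H]1[C@@H](C(O[Si](CC)(CC)CC)C(=O)OC)SC[C@@H]1C[N+](=O)[O-] | intermediate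
51 | methyl 2-{(2S,3S,4S)-3-[(2S,4E,7R,9E)-7-(tert-butyldimethylsilyloxy)-10-iododeca-4,9-dien-2-yl]-4-formylthiolan-2-yl}-2-(triethylsilyloxy)acetate, 3,4-cis | I/C=C/C[C@H](O[Si](C)(C)C(C)(C)C)C/C=C/C[C@H](C)[C@@H]1[C@@H](C(O[Si](CC)(CC)CC)C(=O)OC)SC[C@@H]1C=O | intermediate
52 | methyl 2-{(2S,3S,4R)-3-[(2S,4E,7R,9E)-7-(tert-butyldimethylsilyloxy)-10-iododeca-4,9-dien-2-yl]-4-formylthiolan-2-yl}-2-(triethylsilyloxy)acetate, all-trans | I/C=C/C[C@H](O[Si](C)(C)C(C)(C)C)C/C=C/C[C@H](C)[C@@H]1[C@@H](C(O[Si](CC)(CC)CC)C(=O)OC)SC[C@H]1C=O | intermediate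
53 | 3-lithio derivative of 23 | CC1=C[C@@H](C/C=C/[Sn](C)(C)C)[C@]2(C[C@H]1C)OC(=O)C([Li])=C2OC | intermediate
54 | secondary alcohol joining tetronate C3 of 23 to the formyl carbon of 52, both carbinol epimers | CC1=C[C@@H](C/C=C/[Sn](C)(C)C)[C@]2(C[C@H]1C)OC(=O)C(C(O)[C@@H]1CS[C@H](C(O[Si](CC)(CC)CC)C(=O)OC)[C@H]1[C@@H](C)C/C=C/C[C@H](C/C=C/I)O[Si](C)(C)C(C)(C)C)=C2OC | intermediate
55 | macrocyclic carbinol: 19-membered carbocycle of 60 with O-methyl tetronate, carbinol in place of the acyl ketone, triethylsilyloxy methyl ester in place of the keto acid, tert-butyldimethylsilyl ether on the chain carbinol | CC1=C[C@H]2C/C=C/C=C/C[C@H](O[Si](C)(C)C(C)(C)C)C/C=C/C[C@H](C)[C@@H]3[C@@H](C(O[Si](CC)(CC)CC)C(=O)OC)SC[C@H]3C(O)C3=C(OC)[C@@]2(C[C@H]1C)OC3=O | intermediate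
56 | macrocyclic diol: 55 without the triethylsilyl group | CC1=C[C@H]2C/C=C/C=C/C[C@H](O[Si](C)(C)C(C)(C)C)C/C=C/C[C@H](C)[C@@H]3[C@@H](C(O)C(=O)OC)SC[C@H]3C(O)C3=C(OC)[C@@]2(C[C@H]1C)OC3=O | intermediate
57 | macrocyclic diketone: 3-acyl O-methyl tetronate and α-keto methyl ester, chain carbinol silylated | CC1=C[C@H]2C/C=C/C=C/C[C@H](O[Si](C)(C)C(C)(C)C)C/C=C/C[C@H](C)[C@@H]3[C@@H](C(=O)C(=O)OC)SC[C@H]3C(=O)C3=C(OC)[C@@]2(C[C@H]1C)OC3=O | intermediate
58 | O-methyl tetronate methyl ester of 60 (chain carbinol free) | CC1=C[C@H]2C/C=C/C=C/C[C@H](O)C/C=C/C[C@H](C)[C@@H]3[C@@H](C(=O)C(=O)OC)SC[C@H]3C(=O)C3=C(OC)[C@@]2(C[C@H]1C)OC3=O | intermediate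
59 | methyl ester of 60 | CC1=C[C@H]2C/C=C/C=C/C[C@H](O)C/C=C/C[C@H](C)[C@@H]3[C@@H](C(=O)C(=O)OC)SC[C@H]3C(=O)C3=C(O)[C@@]2(C[C@H]1C)OC3=O | intermediate
60 | CNP0224658.3 | CC1=C[C@H]2C/C=C/C=C/C[C@H](O)C/C=C/C[C@H](C)[C@@H]3[C@@H](C(=O)C(=O)O)SC[C@H]3C(=O)C3=C(O)[C@@]2(C[C@H]1C)OC3=O | target

## Step count and risks

Total: 39 steps. Longest linear sequence: 19 steps (steps 1–4, 6–13 and 33–39, from 1 to 60). The branch from 24 and 25 through 32, 37 and 52 is equally long (steps 14–19, 23, 24, 27, 28 and 31–39).

**Step 9 (key step).** The most likely failure is proton transfer from the doubly activated α-carbon of 14 to the acetylide, which returns ketone with the cis relationship lost or the alkene moved into conjugation. The second risk is incomplete facial selectivity at the carbonyl. Fallback: separate C–C bond formation from carboxylation. Starting from 14, ethynylmagnesium bromide premixed with CeCl3 (a smaller and less basic nucleophile) should give (1S,2R,5R)-1-ethynyl-4,5-dimethyl-2-[2-(triisopropylsilyloxy)ethyl]cyclohex-3-en-1-ol F1. Double deprotonation with n-BuLi and C-acylation of the acetylide with methyl chloroformate then gives 17, which is treated with NaOMe in methanol as in step 9 and rejoins the route at 19.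

**Step 6.** A 1,4 shift of the silyl group from oxygen to the allylic carbanion, or incomplete equilibration of the allylpotassium to its Z form, would lower the yield or the selectivity at the chain-bearing carbon. Fallback: make the same allylborane without a carbanion. The fallback sets out from aldehyde 7. Its partner comes from but-3-yn-1-ol by Crabbé homologation to penta-3,4-dien-1-ol F2 and silylation to triisopropyl(penta-3,4-dien-1-yloxy)silane F3. Hydroboration of F3 with diisopinocampheylborane from (+)-α-pinene at low temperature should give the kinetic Z allylborane 11, which is combined with 7 as in step 6 and returns at 12.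

**Step 27.** Migration of the double bond of 44 out of conjugation with the nitro group toward sulfur under the amine catalyst would stall the Michael addition. Fallback: carry oxygen instead of sulfur through the C–C bond formation. Starting from 38, the same catalyst and (E)-1-methoxy-4-{[(3-nitroprop-2-en-1-yl)oxy]methyl}benzene F4 should give the 4-methoxybenzyl ether analogue of 45, F5. Acetalisation with trimethyl orthoformate and acid gives the dimethyl acetal F6, DDQ frees the primary alcohol F7, and a Mitsunobu reaction with thioacetic acid gives the thioacetate F8. Methanolysis of the thioacetate followed by CF3CO2H in methanol closes the S,O-acetal, and the route is rejoined at 46.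

**Step 34.** Intermolecular coupling to oligomers may compete with ring closure, and the alkenylstannane may be lost by protodestannylation during the slow closure. Fallback: a boron terminus and a Suzuki–Miyaura macrocyclisation. Starting from 21, Takai–Utimoto olefination with 2-(dichloromethyl)-4,4,5,5-tetramethyl-1,3,2-dioxaborolane, CrCl2 and LiI should give the E-alkenylboronate analogue of 23, F9. Lithiation with LiN(iPr)2 and addition to 52 as in step 33 gives the boronate analogue of 54, F10. Ring closure with PdCl2(dppf) and K3PO4 in DMF/H2O at high dilution returns to the route at 55.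

## Further compounds

F1 | step 9 | (1S,2R,5R)-1-ethynyl-4,5-dimethyl-2-[2-(triisopropylsilyloxy)ethyl]cyclohex-3-en-1-ol | CC1=C[C@@H](CCO[Si](C(C)C)(C(C)C)C(C)C)[C@](O)(C#C)C[C@H]1C
F2 | step 6 | penta-3,4-dien-1-ol | C=C=CCCO
F3 | step 6 | triisopropyl(penta-3,4-dien-1-yloxy)silane | C=C=CCCO[Si](C(C)C)(C(C)C)C(C)C
F4 | step 27 | (E)-1-methoxy-4-{[(3-nitroprop-2-en-1-yl)oxy]methyl}benzene | COc1ccc(COC/C=C/[N+](=O)[O-])cc1
F5 | step 27 | (2S,3S)-2-[(2S,4E,7R,9E)-7-(tert-butyldimethylsilyloxy)-10-iododeca-4,9-dien-2-yl]-3-[(4-methoxybenzyloxy)methyl]-4-nitrobutanal | I/C=C/C[C@H](O[Si](C)(C)C(C)(C)C)C/C=C/C[C@H](C)[C@@H]([C@H](COCc1ccc(OC)cc1)C[N+](=O)[O-])C=O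
F6 | step 27 | dimethyl acetal of F5 | I/C=C/C[C@H](O[Si](C)(C)C(C)(C)C)C/C=C/C[C@H](C)[C@@H]([C@H](COCc1ccc(OC)cc1)C[N+](=O)[O-])C(OC)OC
F7 | step 27 | primary alcohol from F6 (4-methoxybenzyl group removed) | I/C=C/C[C@H](O[Si](C)(C)C(C)(C)C)C/C=C/C[C@H](C)[C@@H]([C@H](CO)C[N+](=O)[O-])C(OC)OC
F8 | step 27 | S-acetyl thioester from F7 | I/C=C/C[C@H](O[Si](C)(C)C(C)(C)C)C/C=C/C[C@H](C)[C@@H]([C@H](CSC(C)=O)C[N+](=O)[O-])C(OC)OC
F9 | step 34 | (5S,6R,9R)-4-methoxy-8,9-dimethyl-6-[(E)-3-(4,4,5,5-tetramethyl-1,3,2-dioxaborolan-2-yl)prop-2-en-1-yl]-1-oxaspiro[4.5]deca-3,7-dien-2-one | CC1=C[C@@H](C/C=C/B3OC(C)(C)C(C)(C)O3)[C@]2(C[C@H]1C)OC(=O)C=C2OC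
F10 | step 34 | pinacol boronate analogue of 54, both carbinol epimers | CC1=C[C@@H](C/C=C/B3OC(C)(C)C(C)(C)O3)[C@]2(C[C@H]1C)OC(=O)C(C(O)[C@@H]1CS[C@H](C(O[Si](CC)(CC)CC)C(=O)OC)[C@H]1[C@@H](C)C/C=C/C[C@H](C/C=C/I)O[Si](C)(C)C(C)(C)C)=C2OC
A1 | alternative 1 | 19-membered carbocyclic acid with the E-alkene in place and a carboxyl group instead of the C-methyl group (acetonide diol on the thiolane, two tert-butyldimethylsilyl ethers, methyl tetronate) | CC1=C[C@H]2C/C=C/C=C/C[C@H](O[Si](C)(C)C(C)(C)C)C/C=C/C[C@H](C(=O)O)[C@@H]3[C@@H]([C@H]4COC(C)(C)O4)SC[C@H]3[C@H](O[Si](C)(C)C(C)(C)C)C3=C(OC)[C@@]2(C[C@H]1C)OC3=O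
A2 | alternative 2 | protected macrocyclic 3-acylspirotetronic acid (tert-butyldimethylsilyl ether, triethylsilyloxy tert-butyl ester) | CC1=C[C@H]2C/C=C/C=C/C[C@H](O[Si](C)(C)C(C)(C)C)C/C=C/C[C@H](C)[C@@H]3[C@@H]([C@H](O[Si](CC)(CC)CC)C(=O)OC(C)(C)C)SC[C@H]3C(=O)C3=C(O)[C@@]2(C[C@H]1C)OC3=O
A3 | alternative 3 | 2-tert-butyl 4-methyl 3-(pent-4-en-2-yl)thiolane-2,4-dicarboxylate, all-trans | C=CC[C@H](C)[C@@H]1[C@@H](C(=O)OC(C)(C)C)SC[C@H]1C(=O)OC
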